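## Retrosynthetic overview

- **Feature used:** the C8 side chain C1'(=O)–C2'(O-isovaleryl)=C3'(CH3)2 is the enol ester of an aryl 1,2-diketone. It is read as "tertiary propargylic ester plus one oxygen atom". C1'=O, the C2'–O bond and the C2'=C3' bond all come from Ar–C1'≡C2'–C3'(CH3)2–O-isovaleryl by gold-catalysed oxygen transfer with a 1,2-acyloxy shift from C3' to C2'.
- **Second cut:** the propargylic ester is cut at C8–C1' (Sonogashira coupling) into 8-iodo-7-methoxycoumarin and 2-methylbut-3-yn-2-yl isovalerate.
- **Fragments:** the iodide comes from umbelliferone by C8 iodination and O-methylation. The alkyne ester comes from 2-methylbut-3-yn-2-ol and isovaleric anhydride.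
- **Rings:** no ring is formed. The benzene and pyranone rings of the coumarin are bought intact in umbelliferone.

Key step: step 5

Assumption: the target has no stereocentre and no E/Z element, because C3' carries two methyl groups. It is achiral, so "single enantiomer" means the one constitution drawn.

## Route

Step 1
Reactants: 1 umbelliferone (7-hydroxy-2H-chromen-2-one)
Product: 2 7-hydroxy-8-iodo-2H-chromen-2-one
Conditions: I2 (1.0 equiv), KI, 20% aq NH3, 0 °C to rt; then dil. H2SO4 to pH 3
Reagents that add atoms: iodine, II
Why: Electrophilic aromatic iodination of the phenoxide should go to C8, the position ortho to O7 and flanked by C8a–O1 that is the known preferred site of umbelliferone under basic conditions, and acidification re-closes any opened lactone.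

Step 2
Reactants: 2 7-hydroxy-8-iodo-2H-chromen-2-one
Product: 3 8-iodo-7-methoxy-2H-chromen-2-one
Conditions: MeI, K2CO3, acetone, reflux
Reagents that add atoms: iodomethane, CI
Why: Williamson ether synthesis, in which the acidic 7-OH is deprotonated by carbonate and methylated by SN2 while the C8–I bond and the lactone are inert.

Step 3
Reactants: 4 2-methylbut-3-yn-2-ol; 5 isovaleric anhydride (3-methylbutanoic anhydride)
Product: 6 2-methylbut-3-yn-2-yl 3-methylbutanoate
Conditions: Et3N, DMAP (20 mol %), CH2Cl2, rt to 40 °C
Reagents that add atoms: none
Why: DMAP-catalysed (Steglich-type) acyl transfer from the anhydride should esterify the tertiary carbinol, whose slim ethynyl substituent keeps it accessible, under basic conditions that avoid ionisation.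

Step 4
Reactants: 3 8-iodo-7-methoxy-2H-chromen-2-one; 6 2-methylbut-3-yn-2-yl 3-methylbutanoate
Product: 7 4-(7-methoxy-2-oxo-2H-chromen-8-yl)-2-methylbut-3-yn-2-yl 3-methylbutanoate
Conditions: PdCl2(PPh3)2 (5 mol %), CuI (10 mol %), Et3N, DMF, 45 °C, Ar
Reagents that add atoms: none
Why: Sonogashira coupling, in which oxidative addition into the C8–I bond is much faster than ionisation of a propargylic carboxylate and the tertiary amine base offers no N–H nucleophile for propargylic substitution, so the ester should survive.

Step 5
Reactants: 7 4-(7-methoxy-2-oxo-2H-chromen-8-yl)-2-methylbut-3-yn-2-yl 3-methylbutanoate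
Product: 9 exotimarin H [1-(7-methoxy-2-oxo-2H-chromen-8-yl)-3-methyl-1-oxobut-2-en-2-yl 3-methylbutanoate], via α-oxo gold carbene 8 (not isolated)
Conditions: IPrAuNTf2 (5 mol %, added last), 8-methylquinoline N-oxide (2 equiv), 4 Å MS, DCE, rt to 40 °C
Reagents that add atoms: 8-methylquinoline N-oxide, Cc1cccc2ccc[n+]([O-])c12
Why: Proposed new method: LAu+ activates the C1'≡C2' bond of 7, the N-oxide oxygen adds to the aryl-bearing C1', loss of 8-methylquinoline gives α-oxo gold carbene 8 (C1'=O, C2'=Au), and the isovalerate on C3' moves to C2' through a five-membered dioxolenium ion with release of LAu+, which sets C1'=O, the C2'–O ester bond and the tetrasubstituted C2'=C3' bond in one operation. The closest known reaction types are the gold/N-oxide oxidation of primary and secondary propargylic carboxylates to α-acyloxy enones and the gold-catalysed 1,2-acyloxy shift/sulfoxide oxidation of terminal propargylic esters to α-acyloxy enals, and the new element is the tertiary, aryl-capped carboxylate, a class that is prone to the 3,3-shift. No ring is closed and no stereocentre or E/Z element is formed, since C3' bears two methyl groups. The step needs oxygen delivery to C1' and not to C2', and three biases point the same way: the 7-methoxy-donor arene stabilises positive charge at C1', the σ-withdrawing acyloxy-bearing C3' disfavours charge at C2', and the quaternary C3' shields C2'. The competing acyloxy shifts should not be fatal, because the 1,2-shift gives a vinyl gold carbene at C1' that the same N-oxide oxidises to 9, and the 3,3-shift to the allenyl ester is reversible under gold and cannot drain into an indene since both ortho positions (C7 and C8a) are substituted. With no hydrogen on C3' the 1,2-H shift that competes in secondary substrates is impossible, and dry conditions suppress hydrolysis to the simple enone.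

## Compound list

1 | umbelliferone (7-hydroxy-2H-chromen-2-one) | Oc1ccc2ccc(=O)oc2c1 | starting material
2 | 7-hydroxy-8-iodo-2H-chromen-2-one | Oc1ccc2ccc(=O)oc2c1I | intermediate
3 | 8-iodo-7-methoxy-2H-chromen-2-one | COc1ccc2ccc(=O)oc2c1I | intermediate
4 | 2-methylbut-3-yn-2-ol | CC(C)(O)C#C | starting material
5 | isovaleric anhydride (3-methylbutanoic anhydride) | CC(C)CC(=O)OC(=O)CC(C)C | starting material
6 | 2-methylbut-3-yn-2-yl 3-methylbutanoate | C#CC(C)(C)OC(=O)CC(C)C | intermediate
7 | 4-(7-methoxy-2-oxo-2H-chromen-8-yl)-2-methylbut-3-yn-2-yl 3-methylbutanoate | COc1ccc2ccc(=O)oc2c1C#CC(C)(C)OC(=O)CC(C)C | intermediate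
8 | α-oxo gold carbene (C1'=O, C2'=Au; the IPr ligand on gold is not drawn) | COc1ccc2ccc(=O)oc2c1C(=O)C(=[Au+])C(C)(C)OC(=O)CC(C)C | intermediate
9 | exotimarin H (achiral) | COc1ccc2ccc(=O)oc2c1C(=O)C(OC(=O)CC(C)C)=C(C)C | target

## Step count and risks

Total step count: 5. Longest linear sequence: 4 (1 → 2 → 3 → 7 → 9).

### Step 5 (proposed new method)

**What may go wrong**
- The intramolecular 3,3-acyloxy shift may outrun oxygen transfer. The allenyl ester may then drain irreversibly by proton loss from a C3' methyl group or by hydrolysis.
- The carbene may be intercepted by the neighbouring 7-methoxy oxygen or by a second N-oxide before the acyloxy shift.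

**Fallback (known chemistry, enolate O-acylation logic).** It sets out from 3 and comes back at 9.
- Sonogashira coupling of 3 with 3-methylbut-1-yne (PdCl2(PPh3)2, CuI, Et3N, DMF, sealed tube, 50 °C) should give 7-methoxy-8-(3-methylbut-1-yn-1-yl)-2H-chromen-2-one F1.
- Wacker-type alkyne oxidation (PdBr2, CuBr2, O2, aqueous dioxane, 60 °C) should give 1-(7-methoxy-2-oxo-2H-chromen-8-yl)-3-methylbutane-1,2-dione F2.
- The isopropyl C–H is the only enolisable position of F2. Deprotonation (LiHMDS, THF, −78 °C) and trapping with anhydride 5 should acylate on oxygen, because C-acylation would need a quaternary carbon, and this gives 9.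

### Step 4

**What may go wrong**
- The tertiary propargylic ester may be ionised by Pd(0) or copper, with elimination to the enyne.
- Oxidative addition at the di-ortho-substituted C8–I bond may be slow, so that alkyne homocoupling takes over.

**Fallback.** It sets out from 3 and 4 and comes back at 7.
- The free alcohol 4 is coupled with 3 under the same Sonogashira conditions to give 8-(3-hydroxy-3-methylbut-1-yn-1-yl)-7-methoxy-2H-chromen-2-one F3.
- The ester is introduced only afterwards with 5 (DMAP, Et3N, CH2Cl2, 40 °C) to give 7.

### Step 1

**What may go wrong**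
- Site selectivity may be poor, with attack at C6 or C3 or double iodination.
- The lactone may be opened irreversibly by ammonia.

**Fallback.** It sets out from 1 and comes back at 7. The C8–C1' bond is made by electrophilic formylation instead of halogenation and cross-coupling.
- Duff formylation of 1 (hexamethylenetetramine, TFA, reflux; then aq HCl) should give 7-hydroxy-2-oxo-2H-chromene-8-carbaldehyde F4.
- Methylation (MeI, K2CO3, acetone) gives 7-methoxy-2-oxo-2H-chromene-8-carbaldehyde F5.
- Ohira–Bestmann homologation (dimethyl (1-diazo-2-oxopropyl)phosphonate, K2CO3, MeOH, rt) gives 8-ethynyl-7-methoxy-2H-chromen-2-one F6.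
- Me2Zn-mediated addition of F6 to acetone (toluene, rt) gives 8-(3-hydroxy-3-methylbut-1-yn-1-yl)-7-methoxy-2H-chromen-2-one F3.
- Acylation of F3 with 5 (DMAP, Et3N) gives 7.

## Further compounds

F1 | step 5 | 7-methoxy-8-(3-methylbut-1-yn-1-yl)-2H-chromen-2-one | COc1ccc2ccc(=O)oc2c1C#CC(C)C
F2 | step 5 | 1-(7-methoxy-2-oxo-2H-chromen-8-yl)-3-methylbutane-1,2-dione | COc1ccc2ccc(=O)oc2c1C(=O)C(=O)C(C)C
F3 | step 4 | 8-(3-hydroxy-3-methylbut-1-yn-1-yl)-7-methoxy-2H-chromen-2-one | COc1ccc2ccc(=O)oc2c1C#CC(C)(C)O
F4 | step 1 | 7-hydroxy-2-oxo-2H-chromene-8-carbaldehyde | Oc1ccc2ccc(=O)oc2c1C=O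
F5 | step 1 | 7-methoxy-2-oxo-2H-chromene-8-carbaldehyde | COc1ccc2ccc(=O)oc2c1C=O
F6 | step 1 | 8-ethynyl-7-methoxy-2H-chromen-2-one | COc1ccc2ccc(=O)oc2c1C#C
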